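**Note for whoever takes the bench.** L in the south-east flask moved 0.1 percentage points between its last two readings, less than the scatter of 0.5 points.

| flask | Q | remark | time |
|---|---|---|---|
| south-east | 1 M | the very flask that is asked about, followed so far |  |
| west | 1.5 M | run made earlier |  |
| flask | 1.0 M |  | 8.0 d |
- south-east (time / d: L / %, Q / %): 0.625: 4.8, 9.5; 1.04: 7.7, 7.9; 1.67: 11.2, 7.7; 3.00: 14.3, 6.8; 5.00: 14.8, 7.1; 8.00: 14.9, 5.7
- west (time / d: L / %, Q / %): 1.67: 11.3, 6.6; 2.50: 13.8, 6.6; 4.00: 15.0, 6.6; 8.00: 16.6, 6.1; 12.0: 17.1, 5.5; 20.0: 16.0, 6.4

(standard deviation of a reading: 0.5 percentage points)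
- eta: change nothing and wait 15 d more
- gamma: at 8.0 d take out 90% of the L then present, then wait 15 d
- zeta: at 8.0 d add Q, 50.0% of the amount charged, then wait 15 d
- L taken out counts as made
- the numbers in the tables scatter with a standard deviation of 0.5 percentage points
- additions bring no volume worth counting
- L, in percent of the Q first charged, at 8.0 d
- the option that brings most further L ("none" if no option brings more than 2 percentage points) (eta / gamma / zeta / none)
- L present, with what was taken out counted in, in percent of the Q first charged, after eta
- L present, with what was taken out counted in, in percent of the Q first charged, after zeta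

At 8.00 d the south-east flask reads L 14.9% and Q 5.7%, so about 79.4% of its charge sits in forms I can't see. Q is still there, so I take the standstill for a balance (thermodynamic control): L's gain equals its loss. If the steps are first order, dividing one rate by the other removes time and charge. I therefore pool the level readings of both flasks, at 1 M and 1.5 M, and get s = 15.9%, the L at standstill as a fraction of all the material in the flask.

Percentages below are of the first charge.

eta: L stays at s = 15.9%
gamma: further L = 90% · s · (1 − s) = 12 points
zeta: further L = 50.0% · s = 7.9 points, total 23.8%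

Don't just wait, and take L out rather than add Q, since that gains more.

The forecast reads a “first-order reversible balance” too. It gives now 14.9% (14.4% to 15.4%), below my s by 1.00 point, then g1 15%, g3 22.5%, best gamma.

**Result.** The asked flask gives L 15.8% at 8.0 d, and gamma is best with 12 points further, against 8 points for zeta and 0.079 points for eta; g1 is 15.9% and g3 23.9%. At 8.00 d the asked flask holds G at 43.4%, more than X and J together.

    X ⇌ G (K = 1.60, k = 8.00 × 10⁻⁴ min⁻¹)
    L ⇌ X (K = 1.70, k = 8.40 × 10⁻⁴ min⁻¹)
    L ⇌ J (K = 0.480, k = 3.20 × 10⁻⁴ min⁻¹)
    Q ⇌ L (K = 2.60, k = 1.50 × 10⁻⁴ min⁻¹)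
    G ⇌ Q (k = 0.00210 min⁻¹)

A neighbour flask with the same charge, read at 50 h, held L 12.4%, which is 3.5 points short of s, with Q at 7.1%.

All runs stem from a simulated flask on assumed constants; noise was put on by code.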